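**Plan**

Numbering of the target: C1 ring C=O, C2=C3, C4 ring CHOH, C5 quaternary C–OH, C6 CHOAc, C7–C18 dodecyl chain; O4, O5, O6 are the oxygens on C4, C5, C6.
Enabling feature: C4–C5–C6 with O4/O5/O6 is a hidden dihydroxyacetone. With C5 as the ketone of a 1,3-dioxan-5-one ring (acetonide across O4 and O6), the tertiary α-ketol C1(=O)–C5(OH) of the cyclopentenone becomes the product of an acyl-anion (benzoin-type) closure of an aldehyde C1 onto C5.
Retrosynthetic cuts, in order: O6–acetyl (from O5 by 1,2-acyl shift), C2=C3 (dehydrogenation), C1–C5 (ring closure), then C6–C7 and C3–C4 (two auxiliary-controlled alkylations of the dioxanone); the aldehyde C1 comes from a terminal alkene.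
Forward order: butenyl and dodecyl are attached to the dioxanone hydrazone, ozone unveils ketone and aldehyde together, the five-membered ring closes C1–C5 onto the temporary dioxane ring, the enone is introduced, and the acetonide is taken out last.
Stereochemistry: C4 and C6 from the SAMP auxiliary (trans-4,6, both S); C5 from the enforced cis fusion of the new ring on the dioxane (O5 trans to O4); the acetate ends on O6 because O4 is trans to O5 on the ring and cannot accept it.

Key step: step 5

Remarks on the chemistry:
- The C=N geometry of the hydrazone intermediates is left unspecified in the SMILES; it is lost on cleavage.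
- The sense of induction is taken from the standard model for ketone SAMP hydrazones (electrophile anti to the pyrrolidine ring). Applied to this α-oxygenated ring ketone it corresponds to the (S) descriptor at both alkylated carbons; this assignment is by analogy.
- 4-Iodobut-1-ene is taken as a purchasable reagent.

**Route**

Step 1
Reactants: 1 2,2-dimethyl-1,3-dioxan-5-one; 2 (S)-1-amino-2-(methoxymethyl)pyrrolidine (SAMP)
Product: 3 (S)-N-(2,2-dimethyl-1,3-dioxan-5-ylidene)-2-(methoxymethyl)pyrrolidin-1-amine
Conditions: cyclohexane, reflux, Dean–Stark trap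
Reagents that add atoms: none
Why: Hydrazone formation by condensation of the hydrazine with the ketone, driven by azeotropic removal of water; no stereocentre is formed.

Step 2
Reactants: 3 the SAMP hydrazone; 4 4-iodobut-1-ene
Product: 6 (S)-N-[(4S)-4-(but-3-en-1-yl)-2,2-dimethyl-1,3-dioxan-5-ylidene]-2-(methoxymethyl)pyrrolidin-1-amine, via lithium azaenolate 5 (not isolated)
Conditions: t-BuLi, THF, −78 °C; then 4, −100 °C to rt
Reagents that add atoms: none
Why: Enders SAMP-hydrazone alkylation; the lithium azaenolate, held rigid by chelation of lithium to the methoxymethyl oxygen, should be alkylated on the face remote from the pyrrolidine ring, which sets C4 as (S).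

Step 3
Reactants: 6 the monoalkylated hydrazone; 7 1-iodododecane
Product: 9 (S)-N-[(4S,6S)-4-(but-3-en-1-yl)-6-dodecyl-2,2-dimethyl-1,3-dioxan-5-ylidene]-2-(methoxymethyl)pyrrolidin-1-amine, via lithium azaenolate 8 (not isolated)
Conditions: t-BuLi, THF, −78 °C; then 7, −100 °C to rt
Reagents that add atoms: none
Why: Second Enders alkylation; metalation should occur at the unsubstituted α′-carbon and the same auxiliary-controlled facial bias sets C6 as (S), trans to the butenyl group, which is the anti O4/O6 pattern of the target.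

Step 4
Reactants: 9 the trans-dialkylated hydrazone
Product: 11 3-[(4S,6S)-6-dodecyl-2,2-dimethyl-5-oxo-1,3-dioxan-4-yl]propanal, via keto ozonide 10 (not isolated)
Conditions: O3, CH2Cl2, −78 °C; then Me2S, −78 °C to rt
Reagents that add atoms: ozone, O=[O+][O-]
Why: Ozonolysis should cleave the terminal alkene to the aldehyde C1 and, in the same operation, the hydrazone C=N to the ketone C5 under non-basic conditions that do not epimerize C4 or C6; the auxiliary leaves as its N-nitrosamine.

Step 5
Reactants: 11 the keto aldehyde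
Product: 12 (4S,4aR,7aS)-4-dodecyl-4a-hydroxy-2,2-dimethylhexahydrocyclopenta[d][1,3]dioxin-5(4H)-one (cis ring fusion)
Conditions: 2-(pentafluorophenyl)-6,7-dihydro-5H-pyrrolo[2,1-c][1,2,4]triazol-2-ium tetrafluoroborate (cat.), Et3N (cat.), CH2Cl2, high dilution, rt
Reagents that add atoms: none
Why: The carbene generated from the triazolium salt adds to the aldehyde C1, proton transfer gives the Breslow intermediate (an acyl anion equivalent), this adds to the ketone C5, and collapse releases the carbene and the α-ketol. The closest known reaction type is the carbene-catalysed intramolecular crossed aldehyde–ketone benzoin reaction that gives five-membered cyclic acyloins fused cis to an existing ring. The cyclopentanone ring C1–C2–C3–C4–C5 closes in the 5-exo-trig mode. The new stereocentre C5 is controlled by the temporary dioxane ring: the two-carbon tether on C4 can reach the neighbouring carbonyl carbon only from its own face (tether pseudo-axial), so the fusion should be cis, placing O5 trans to O4 and fixing C5 relative to C6. The step needs chemoselectivity (only the aldehyde can form the acyl anion, and the ketone is a strong acceptor because of its two α-oxygens), closure in preference to intermolecular benzoin (dilution), and retention at C4 and C6 (weak amine base, room temperature).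

Step 6
Reactants: 12 the bicyclic α-ketol
Product: 13 (4S,4aR,7aS)-4-dodecyl-2,2-dimethyl-5-oxohexahydrocyclopenta[d][1,3]dioxin-4a(4H)-yl acetate
Conditions: Ac2O, DMAP (4-dimethylaminopyridine), Et3N, CH2Cl2, rt to 40 °C
Reagents that add atoms: acetic anhydride, CC(=O)OC(C)=O
Why: Nucleophilic-catalysed acylation should acetylate the only hydroxyl present, the tertiary α-ketol O5, so the regiochemistry is unambiguous; no stereocentre is touched.

Step 7
Reactants: 13 the tertiary acetate
Product: 14 (4S,4aR,7aS)-4-dodecyl-2,2-dimethyl-5-[(trimethylsilyl)oxy]-4,7-dihydrocyclopenta[d][1,3]dioxin-4a(7aH)-yl acetate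
Conditions: Me3SiOTf, Et3N, CH2Cl2, 0 °C
Reagents that add atoms: trimethylsilyl trifluoromethanesulfonate, C[Si](C)(C)OS(=O)(=O)C(F)(F)F
Why: Soft enolization should give the silyl enol ether towards C2, the only enolizable α-position because C5 is quaternary, without disturbing the acetate or the acetonide.

Step 8
Reactants: 14 the silyl enol ether
Product: 15 (4S,4aR,7aS)-4-dodecyl-2,2-dimethyl-5-oxo-4,5-dihydrocyclopenta[d][1,3]dioxin-4a(7aH)-yl acetate
Conditions: Pd(OAc)2 (1 equiv), MeCN, rt
Reagents that add atoms: none
Why: Saegusa–Ito oxidation; the enol ether is converted to the enolate of divalent palladium and β-hydride elimination of H3 should give the C2=C3 enone with release of zerovalent palladium, C4 being safe because C5 carries no hydrogen for elimination of O4.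

Step 9
Reactants: 15 the enone acetonide acetate
Product: 17 (1S)-1-[(1S,5S)-1,5-dihydroxy-2-oxocyclopent-3-en-1-yl]tridecyl acetate (the target), via tertiary acetate diol 16 (not isolated)
Conditions: AcOH/H2O/THF (4:1:1), 40 °C; then Et3N (cat.), CH2Cl2, 0 °C
Reagents that add atoms: none
Why: Acid hydrolysis should remove the strained trans-4,6-acetonide, and in the liberated diol the acetyl group should move from the tertiary, ketone-flanked O5 to the adjacent secondary O6 through a five-membered cyclic orthoacid (1,2-acyl migration to the less hindered oxygen), while O4, trans to O5 on the ring, cannot take part; no stereocentre changes.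

**Compound list**

1 | 2,2-dimethyl-1,3-dioxan-5-one | CC1(C)OCC(=O)CO1 | starting material
2 | (S)-1-amino-2-(methoxymethyl)pyrrolidine (SAMP) | COC[C@@H]1CCCN1N | starting material
3 | (S)-N-(2,2-dimethyl-1,3-dioxan-5-ylidene)-2-(methoxymethyl)pyrrolidin-1-amine | COC[C@@H]1CCCN1N=C1COC(C)(C)OC1 | intermediate
4 | 4-iodobut-1-ene | C=CCCI | starting material
5 | lithium azaenolate of 3 (lithiated at ring C4) | COC[C@@H]1CCCN1[N-]C1=COC(C)(C)OC1.[Li+] | intermediate
6 | (S)-N-[(4S)-4-(but-3-en-1-yl)-2,2-dimethyl-1,3-dioxan-5-ylidene]-2-(methoxymethyl)pyrrolidin-1-amine | C=CCC[C@@H]1OC(C)(C)OCC1=NN1CCC[C@H]1COC | intermediate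
7 | 1-iodododecane | CCCCCCCCCCCCI | starting material
8 | lithium azaenolate of 6 (lithiated at the unsubstituted α′-carbon) | C=CCC[C@@H]1OC(C)(C)OC=C1[N-]N1CCC[C@H]1COC.[Li+] | intermediate
9 | (S)-N-[(4S,6S)-4-(but-3-en-1-yl)-6-dodecyl-2,2-dimethyl-1,3-dioxan-5-ylidene]-2-(methoxymethyl)pyrrolidin-1-amine (trans-4,6) | CCCCCCCCCCCC[C@@H]1OC(C)(C)O[C@@H](CCC=C)C1=NN1CCC[C@H]1COC | intermediate
10 | (4S,6S)-4-dodecyl-2,2-dimethyl-6-[2-(1,2,4-trioxolan-3-yl)ethyl]-1,3-dioxan-5-one (keto ozonide, trioxolane carbon undefined) | CCCCCCCCCCCC[C@@H]1OC(C)(C)O[C@@H](CCC2OCOO2)C1=O | intermediate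
11 | 3-[(4S,6S)-6-dodecyl-2,2-dimethyl-5-oxo-1,3-dioxan-4-yl]propanal | CCCCCCCCCCCC[C@@H]1OC(C)(C)O[C@@H](CCC=O)C1=O | intermediate
12 | (4S,4aR,7aS)-4-dodecyl-4a-hydroxy-2,2-dimethylhexahydrocyclopenta[d][1,3]dioxin-5(4H)-one, cis-fused | CCCCCCCCCCCC[C@@H]1OC(C)(C)O[C@H]2CCC(=O)[C@@]12O | intermediate
13 | (4S,4aR,7aS)-4-dodecyl-2,2-dimethyl-5-oxohexahydrocyclopenta[d][1,3]dioxin-4a(4H)-yl acetate | CCCCCCCCCCCC[C@@H]1OC(C)(C)O[C@H]2CCC(=O)[C@@]12OC(C)=O | intermediate
14 | (4S,4aR,7aS)-4-dodecyl-2,2-dimethyl-5-[(trimethylsilyl)oxy]-4,7-dihydrocyclopenta[d][1,3]dioxin-4a(7aH)-yl acetate | CCCCCCCCCCCC[C@@H]1OC(C)(C)O[C@H]2CC=C(O[Si](C)(C)C)[C@@]12OC(C)=O | intermediate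
15 | (4S,4aR,7aS)-4-dodecyl-2,2-dimethyl-5-oxo-4,5-dihydrocyclopenta[d][1,3]dioxin-4a(7aH)-yl acetate | CCCCCCCCCCCC[C@@H]1OC(C)(C)O[C@H]2C=CC(=O)[C@@]12OC(C)=O | intermediate
16 | (1R,5S)-5-hydroxy-1-[(1S)-1-hydroxytridecyl]-2-oxocyclopent-3-en-1-yl acetate | CCCCCCCCCCCC[C@H](O)[C@]1(OC(C)=O)C(=O)C=C[C@@H]1O | intermediate
17 | (1S)-1-[(1S,5S)-1,5-dihydroxy-2-oxocyclopent-3-en-1-yl]tridecyl acetate | CCCCCCCCCCCC[C@H](OC(C)=O)[C@]1(O)C(=O)C=C[C@@H]1O | target

**Count and risks**

Total step count: 9. Longest linear sequence: 9 steps (from 1).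

Steps most likely to fail:

Step 5. The amine base may epimerize the α-alkoxy ketone centres C4/C6 before ring closure, or aldol and intermolecular benzoin pathways may compete. Fallback: setting out from 11, the C1–C5 bond would be made reductively instead. SmI2, t-BuOH, THF, −78 °C should convert the aldehyde into its ketyl, which adds to the ketone under essentially neutral conditions to give the cis-fused pinacol diol F1 (cis fusion for the same geometric reason). Oxidation of the secondary carbinol of F1 with SO3·pyridine, DMSO, Et3N (Parikh–Doering oxidation) would rejoin the route at 12.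

Step 6. Acetylation of the congested tertiary hydroxyl may be too slow. Fallback: setting out from 12, O5 is left unacylated and the acetate is placed at the end by diol recognition. Me3SiOTf/Et3N should give the bis(trimethylsilyl) compound F2 (silyl enol ether plus O5 silyl ether). Pd(OAc)2 in MeCN should give the enone silyl ether F3. Aqueous AcOH should remove the silyl ether and the acetonide to give the triol F4. Tin-mediated monoacylation (Me2SnCl2 cat., AcCl, i-Pr2NEt, THF, 0 °C) would then address the only diol able to form a five-membered stannylene (O5/O6) and acylate its secondary oxygen O6, arriving at 17.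

Step 9. The acetyl shift may stop short, run on from O6 to O4, or the acetate may be lost during hydrolysis. Fallback: setting out from 12, the hydroxyls are told apart by protecting groups instead of by acyl migration. Camphorsulfonic acid (cat.) in acetone should transpose the strained trans-4,6-acetonide to the five-membered spiro 5,6-acetonide F5, freeing O4. t-BuMe2SiOTf/Et3N should give the silyl ether/silyl enol ether F6. Pd(OAc)2 in MeCN should give the enone F7. Aqueous AcOH at rt should remove the acetonide with the silyl ether retained, giving the diol F8. Ac2O, pyridine, DMAP should acetylate the secondary O6 to give the acetate F9. HF·pyridine in THF would remove the silyl ether to arrive at 17.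

Further compounds
F1 | step 5 | cis-fused pinacol diol: 4-dodecyl-2,2-dimethylhexahydrocyclopenta[d][1,3]dioxine-4a,5-diol, configuration at C4, C4a, C7a as in 12, 4a-OH and 5-OH cis | CCCCCCCCCCCC[C@@H]1OC(C)(C)O[C@H]2CC[C@H](O)[C@@]12O
F2 | step 6 | bis(trimethylsilyl) compound: 5-silyl enol ether and 4a-O-silyl ether of 12 | CCCCCCCCCCCC[C@@H]1OC(C)(C)O[C@H]2CC=C(O[Si](C)(C)C)[C@@]12O[Si](C)(C)C
F3 | step 6 | enone silyl ether: 4-dodecyl-2,2-dimethyl-4a-[(trimethylsilyl)oxy]-4a,7a-dihydrocyclopenta[d][1,3]dioxin-5(4H)-one, configuration as in 12 | CCCCCCCCCCCC[C@@H]1OC(C)(C)O[C@H]2C=CC(=O)[C@@]12O[Si](C)(C)C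
F4 | step 6 | triol: (4S,5R)-4,5-dihydroxy-5-[(1S)-1-hydroxytridecyl]cyclopent-2-en-1-one | CCCCCCCCCCCC[C@H](O)[C@]1(O)C(=O)C=C[C@@H]1O
F5 | step 9 | spiro 5,6-acetonide with free C4 hydroxyl: 3-dodecyl-9-hydroxy-2,2-dimethyl-1,4-dioxaspiro[4.4]nonan-6-one, configuration at C4, C5, C6 of the target numbering as in 17 | CCCCCCCCCCCC[C@@H]1OC(C)(C)O[C@]12C(=O)CC[C@@H]2O
F6 | step 9 | silyl ether/silyl enol ether of F5 (O4 and the C1 enol oxygen both carry t-BuMe2Si) | CCCCCCCCCCCC[C@@H]1OC(C)(C)O[C@]12C(O[Si](C)(C)C(C)(C)C)=CC[C@@H]2O[Si](C)(C)C(C)(C)C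
F7 | step 9 | enone: 4-O-silylated cyclopentenone carrying the spiro 5,6-acetonide | CCCCCCCCCCCC[C@@H]1OC(C)(C)O[C@]12C(=O)C=C[C@@H]2O[Si](C)(C)C(C)(C)C
F8 | step 9 | diol: 4-O-(tert-butyldimethylsilyl) ether of triol F4 (O5 and O6 free) | CCCCCCCCCCCC[C@H](O)[C@]1(O)C(=O)C=C[C@@H]1O[Si](C)(C)C(C)(C)C
F9 | step 9 | 4-O-(tert-butyldimethylsilyl) ether of the target 17 | CCCCCCCCCCCC[C@H](OC(C)=O)[C@]1(O)C(=O)C=C[C@@H]1O[Si](C)(C)C(C)(C)C
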